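## The problem

The target (22) is a sesquineolignan made of three C6–C3 units. Ring A carries the (E)-3-hydroxypropenyl chain and is fused to a 1,4-dioxane containing C7 and C8. C7 bears ring B, which is fused to a second dioxane containing C7' and C8'. C7' bears ring C, a free catechol.

The two dioxanes are wired in opposite senses. On ring A the oxygen para to the side chain is bonded to C8 (the carbon with the CH2OH arm C9) and the meta oxygen to the benzylic C7. On ring B the oxygen para to C7 is bonded to the benzylic C7' and the meta oxygen to C8'. A synthesis must therefore decide, for each dioxane, which aryl oxygen goes to which carbon.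

There are four stereocentres (7R, 8R, 7'R, 8'R), and each dioxane is trans. Within a pair one centre can direct the other, but the two pairs are insulated by ring B, so each pair needs its own reagent control.

The catechol (air, base), the para-oxygenated cinnamyl alcohol (acid, hydrogenation) and the benzylic C7–O and C7'–O bonds (acid ionisation, hydrogenolysis) restrict the end game to neutral, non-reductive chemistry. Benzyl-type protection is therefore excluded.

The feature that opens the structure is C8. It is bonded to a phenolic oxygen of ring A, to a one-carbon arm at the ester or alcohol level, to hydrogen and to the carbinol carbon C7 that carries ring B. This is the pattern of an α-aryloxy-β-hydroxy ester, which is a phenol, a carbene carbon and an aldehyde joined at one atom. The second ring A oxygen can then be introduced as a halogen ortho to the phenol oxygen and replaced by the C7 hydroxyl, which leaves the C7–O bond intact.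

## Retrosynthesis

**22 from 21.** No skeletal bond is cut. All five hydroxyls of 22 are traced to triisopropylsilyl ethers in 21. Silyl ethers are the only class that can be removed without acid, hydrogen or an oxidant. The triisopropyl variant is chosen over smaller silyl groups because aryl and primary alkyl triisopropylsilyl ethers resist the alkoxide and carbonate bases used earlier. The forward step must be one buffered fluoride treatment.

**21 from 20.** The cut is the aryl–O bond between the ring A carbon meta to the side chain and the oxygen on C7. The neighbouring cut, C7–O with a ring A phenol attacking a C7 electrophile, would put the benzylic stereocentre through a substitution with SN1/SN2 ambiguity. The aryl–O cut leaves both stereocentres as spectators. The bromide in 20 is meta to the side chain and not activated for addition–elimination, so copper catalysis is required. In 20 the C9 oxygen must be capped, because a free C9 hydroxyl could close an isomeric six-membered ring onto the same bromide.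

**20 from 19 from 18.** These are protection and oxidation-level changes only. C9 and the terminus of the side chain are both traced to ethyl esters in 18, so one hydride operation delivers both primary alcohols. This is why ring A carries an acrylate ester and not a nitrile through the coupling. With a nitrile the side chain would have to be built afterwards in three further steps.

**18 from 15, 16 and 12 (key cut).** The O–C8 and C7–C8 bonds are cut together. The stepwise neighbour first makes an aryloxyacetate and then runs an auxiliary-controlled aldol. That costs two to three steps and a stoichiometric controller. Cutting O–C8 alone, as a substitution at C8 of a diol ester, would invert C8 and face a choice between two hydroxyls. The three-component cut reduces 18 to a one-step phenol (15), commercial ethyl diazoacetate (16) and the ring B and C aldehyde (12). The forward reaction must capture the carbene-derived enol by the aldehyde faster than it tautomerises. It must also be syn and face selective under a chiral phosphoric acid.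

**15 from 13 and 14.** The alkene is cut by Wittig logic. The stabilised ylide 14 sets the E geometry and brings the ester that step 10 will reduce.

**12 from 10.** The aldehyde is traced to a nitrile, which survives the aldol, the hydride and the base that precede it.

**10 from 9.** The aryl–O bond para to the nitrile is cut. Because this dioxane has the opposite regiochemistry, the leaving group sits para to the nitrile, and fluoride displacement by the C7' alkoxide needs no metal.

**9 from 8 from 7.** These are silylation of C9'–OH and reductive removal of the auxiliary.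

**7 from 5 and 2.** The C7'–C8' bond is cut as an auxiliary-controlled syn aldol between the aryloxyacetyl imide 5 and the ring C aldehyde 2. Established chemistry is used here on purpose, so that the route contains only one unprecedented step. The logic is the same as for ring A: a syn aldol followed by a closure that retains configuration gives the trans dioxane.

**5 from 3 and 4; 2 from 1.** 5 is cut at the ether C–O bond into phenol 3 and the chloroacetyl imide 4. 2 is the bis-silyl ether of 1.

## Roads not taken

**Alternative 1:** chiral pool plus anodic ring closure. The cut is the O–C7' bond of the ring B dioxane. (R)-3-(3,4-Dihydroxyphenyl)lactic acid (danshensu, A1) would supply ring C, C7', C8' and C9'. Etherification of its ester with a ring B phenol, with inversion at C8', followed by reduction would give the cyclisation substrate A2. Two-electron anodic oxidation of the catechol of A2, tautomerisation to the para-quinone methide at C7' and addition of the ring B phenol would close the dioxane to A3.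

- Merits: C8' comes from the pool, the key step needs no reagent and no catechol protection, and A3 is only a protection and an ester-to-aldehyde change away from a fragment like 12.
- Weak points: C7' is set only by 1,2-induction from C8' in a quinone methide addition, so trans selectivity is not guaranteed. The ortho-quinone can be intercepted on the ring before it tautomerises. A3 is itself a catechol of similar oxidation potential, so over-oxidation and oligomers threaten. The phenol para to an ester is a weak nucleophile.
- Scope: the method cannot be repeated on ring A. There the benzylic carbon C7 sits on ring B, whose oxygens are both alkylated, so no quinone methide can be generated.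
- Comparison: for the ring B fragment alone this road is better in atom and redox economy than the auxiliary aldol used here. Against that, the chosen plan sets reagent control of both C7' and C8' in one aldol, and one stereochemical logic serving both dioxanes.

**Alternative 2:** palladium allyl closure with vinyl as masked hydroxymethyl. The cut is the O–C8' bond of the ring B dioxane. A zerovalent palladium phosphine catalyst would ionise the allylic carbonate A4. The ring B phenoxide would attack the internal allyl terminus to give the trans vinyl benzodioxane A5. The vinyl group would later be cleaved oxidatively and reduced to CH2OH.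

- Merits: the closure is catalytic and nearly neutral, the six-membered ring is strongly favoured over the eight-membered one, and it is milder than the strong-base closure of step 6.
- Weak points: C7' must already exist as a benzylic, allylic aryl ether. That C–O bond is itself ionisable by the catalyst, and it can be lost by β-elimination from the allyl complex to a diene. The C8' configuration then rests on 1,2-induction or on a matched ligand.
- Weak points for this target: oxidative cleavage of the vinyl group must be run beside electron-rich arenes. The benzyl ethers of A5 would have to be removed at the end without hydrogenolysis, because of the cinnamyl alkene and two benzylic C–O bonds.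
- Comparison: this road also solves only ring B. Its catalytic, auxiliary-free closure is a real advantage. The chosen plan answers with protecting groups that all fall to fluoride, no oxidative cleavage step, and both stereocentres of each dioxane made in one event.

**Alternative 3:** ring A and its dioxane by alkyne cyclotrimerisation. The cut removes three C–C bonds of ring A. A cationic monovalent rhodium bisphosphine catalyst would join the two alkynyl ethers of diyne A6 with the terminal alkyne of enyne A7. The product A8 is the fully silylated target carrying a trimethylsilyl group on ring A.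

- Merits: this is the most convergent of all the plans. One step makes ring A, its dioxane and the side-chain attachment. The C7/C8 stereocentres come from a syn diol with both C–O bonds intact, and no hindered C–O coupling is needed.
- Weak points: A6 is a research problem in itself. Alkynyl ethers of secondary alcohols are hard to make. The benzylic one at C7 is prone to sigmatropic and retro-ene decomposition to ketenes near room temperature.
- Further weak points: the enyne alkene and alkyne homotrimerisation compete. The silicon steering group must afterwards be removed from the arene, which normally needs acid that the benzylic ethers and the allylic system do not tolerate.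
- Comparison: in bonds formed per step this road beats the chosen plan, and it avoids an aryl halide altogether. The chosen plan sets against it trivially available coupling partners (15, 16) and an auxiliary aldol that forms the same C7–C8 bond if the new step fails.

Key step: step 9

Assumption: the (R) enantiomer of the phosphoric acid is taken to deliver the (2S,3R) aldol 18; if the sense of induction is the opposite, the (S) acid is used with no other change.
Assumption: (S)-4-benzyl-3-(chloroacetyl)oxazolidin-2-one (4) is treated as a purchased compound.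

## Route

Step 1
Reactants: 1 3,4-dihydroxybenzaldehyde
Product: 2 3,4-bis(triisopropylsilyloxy)benzaldehyde
Conditions: TIPSCl (2.4 equiv), imidazole (5 equiv), DMAP (cat.), DMF, 0 °C to rt
Reagents that add atoms: chlorotriisopropylsilane (TIPSCl), CC(C)[Si](Cl)(C(C)C)C(C)C
Why: Standard phenol silylation; triisopropylsilyl is chosen because its aryl ethers resist the bases of steps 6 and 12 and still fall to fluoride in step 13.

Step 2
Reactants: 3 4-fluoro-3-hydroxybenzonitrile; 4 (S)-4-benzyl-3-(chloroacetyl)oxazolidin-2-one
Product: 5 (S)-4-benzyl-3-[(5-cyano-2-fluorophenoxy)acetyl]oxazolidin-2-one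
Conditions: K2CO3 (1.5 equiv), NaI (10 mol %), MeCN, rt
Reagents that add atoms: none
Why: Williamson ether synthesis; the weakly basic phenoxide attacks the activated CH2–halogen carbon (iodide-assisted SN2) much faster than the imide carbonyl or the aryl fluoride.

Step 3
Reactants: 5 (S)-4-benzyl-3-[(5-cyano-2-fluorophenoxy)acetyl]oxazolidin-2-one; 2 3,4-bis(triisopropylsilyloxy)benzaldehyde
Product: 7 (S)-4-benzyl-3-[(2S,3R)-2-(5-cyano-2-fluorophenoxy)-3-hydroxy-3-[3,4-bis(triisopropylsilyloxy)phenyl]propanoyl]oxazolidin-2-one, via dibutylboron enolate 6 (not isolated)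
Conditions: Bu2BOTf (1.3 equiv), iPr2NEt (1.5 equiv), CH2Cl2, −78 to 0 °C; then 2, −78 to 0 °C; pH 7 buffer, MeOH, H2O2, 0 °C
Reagents that add atoms: dibutylboron triflate, CCCCB(CCCC)OS(=O)(=O)C(F)(F)F (its Bu2B group is held in 6 and leaves on work-up)
Why: Evans syn aldol reaction of a glycolate-type imide; the (Z)-boron enolate 6 reacts through a Zimmerman–Traxler chair with the auxiliary carbonyl turned away from the enolate oxygen, so the aldehyde meets the face opposite the benzyl group and C8' (2S) and C7' (3R) are set together, syn.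

Step 4
Reactants: 7 (S)-4-benzyl-3-[(2S,3R)-2-(5-cyano-2-fluorophenoxy)-3-hydroxy-3-[3,4-bis(triisopropylsilyloxy)phenyl]propanoyl]oxazolidin-2-one
Product: 8 3-{[(1R,2R)-1-[3,4-bis(triisopropylsilyloxy)phenyl]-1,3-dihydroxypropan-2-yl]oxy}-4-fluorobenzonitrile
Conditions: LiBH4 (2 equiv), MeOH (2 equiv), THF, 0 °C
Reagents that add atoms: none
Why: Reductive removal of the oxazolidinone auxiliary; LiBH4 reduces the imide to the primary alcohol and leaves the nitrile, the aryl fluoride and the silyl ethers alone, and no stereocentre is touched.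

Step 5
Reactants: 8 3-{[(1R,2R)-1-[3,4-bis(triisopropylsilyloxy)phenyl]-1,3-dihydroxypropan-2-yl]oxy}-4-fluorobenzonitrile
Product: 9 3-{[(1R,2R)-1-[3,4-bis(triisopropylsilyloxy)phenyl]-1-hydroxy-3-(triisopropylsilyloxy)propan-2-yl]oxy}-4-fluorobenzonitrile
Conditions: TIPSCl (1.2 equiv), imidazole (2.5 equiv), CH2Cl2, 0 °C to rt
Reagents that add atoms: chlorotriisopropylsilane (TIPSCl), CC(C)[Si](Cl)(C(C)C)C(C)C
Why: Selective silylation of the primary over the hindered secondary benzylic hydroxyl; the C9' oxygen must be capped because it could otherwise close an isomeric six-membered ring in step 6, and the bulky group is slow to migrate to the neighbouring alkoxide.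

Step 6
Reactants: 9 3-{[(1R,2R)-1-[3,4-bis(triisopropylsilyloxy)phenyl]-1-hydroxy-3-(triisopropylsilyloxy)propan-2-yl]oxy}-4-fluorobenzonitrile
Product: 10 (2R,3R)-2-[3,4-bis(triisopropylsilyloxy)phenyl]-3-[(triisopropylsilyloxy)methyl]-2,3-dihydro-1,4-benzodioxine-6-carbonitrile
Conditions: KN(SiMe3)2 (1.1 equiv), THF, 0 °C to rt
Reagents that add atoms: none
Why: Intramolecular nucleophilic aromatic substitution (SNAr); the C7' alkoxide displaces the fluoride para to the nitrile through a six-membered transition state, and since the C7'–O bond is never broken the syn pair becomes the trans (2R,3R) dioxane.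

Step 7
Reactants: 10 (2R,3R)-2-[3,4-bis(triisopropylsilyloxy)phenyl]-3-[(triisopropylsilyloxy)methyl]-2,3-dihydro-1,4-benzodioxine-6-carbonitrile
Product: 12 (2R,3R)-2-[3,4-bis(triisopropylsilyloxy)phenyl]-3-[(triisopropylsilyloxy)methyl]-2,3-dihydro-1,4-benzodioxine-6-carbaldehyde, via diisobutylaluminium aldimine 11 (not isolated)
Conditions: iBu2AlH (1.3 equiv), toluene, −78 to −40 °C; then 1 M aq. HCl, 0 °C
Reagents that add atoms: diisobutylaluminium hydride, CC(C)C[AlH]CC(C)C (aluminium in 11 only); water, O (the aldehyde oxygen)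
Why: Partial reduction of an aryl nitrile; one hydride is delivered, the aluminium aldimine 11 is stable at low temperature and is hydrolysed to the aldehyde on brief cold acidic work-up, which the triisopropylsilyl ethers tolerate.

Step 8
Reactants: 13 3-bromo-4-hydroxybenzaldehyde; 14 ethyl (triphenylphosphoranylidene)acetate
Product: 15 ethyl (E)-3-(3-bromo-4-hydroxyphenyl)prop-2-enoate
Conditions: 14 (1.5 equiv), toluene, 90 °C
Reagents that add atoms: none
Why: Wittig olefination with a stabilised ylide, which is E-selective and tolerates the free phenol.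

Step 9
Reactants: 15 ethyl (E)-3-(3-bromo-4-hydroxyphenyl)prop-2-enoate; 16 ethyl diazoacetate; 12 (2R,3R)-2-[3,4-bis(triisopropylsilyloxy)phenyl]-3-[(triisopropylsilyloxy)methyl]-2,3-dihydro-1,4-benzodioxine-6-carbaldehyde
Product: 18 ethyl (2S,3R)-2-{2-bromo-4-[(E)-3-ethoxy-3-oxoprop-1-enyl]phenoxy}-3-hydroxy-3-[(2R,3R)-2-[3,4-bis(triisopropylsilyloxy)phenyl]-3-[(triisopropylsilyloxy)methyl]-2,3-dihydro-1,4-benzodioxin-6-yl]propanoate, via aryloxy ketene hemiacetal enol 17 (not isolated)
Conditions: 12 (1 equiv), 15 (2 equiv), Rh2(OAc)4 (2 mol %), (R)-TRIP [(R)-3,3'-bis(2,4,6-triisopropylphenyl)-1,1'-binaphthyl-2,2'-diyl hydrogen phosphate] (10 mol %), 4 Å molecular sieves, CH2Cl2, −20 °C; 16 (2.5 equiv) added over 6 h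
Reagents that add atoms: none
Why: Proposed new method: Rh2(OAc)4 (divalent rhodium) decomposes 16 to the rhodium carbene, the phenol oxygen of 15 adds to it, and the protic oxonium ylide relaxes to the free enol 17 (aryloxy cis to the enol OH), which the phosphoric acid holds through its P=O while its P–OH activates aldehyde 12, so that C–C bond formation in a closed, chair-like hydrogen-bonded array outruns the 1,2-proton shift that would give the plain O–H insertion product. The closest known reaction type is the rhodium carbene and chiral Brønsted acid three-component coupling of diazo esters, alcohols and aldehydes or imines through trapped oxonium ylides; new here is the combination of a phenol, an acceptor-only diazoacetate and an electron-rich aryl aldehyde. No ring is closed; the O–C8 and C7–C8 bonds are formed. C8 (S in 18, because the ester outranks C7) and C7 (R) are both created in the aldol event: their syn relationship follows from the cis enol reacting through the closed array, their absolute sense from the phosphoric acid, the dioxane stereocentres of 12 being too remote to interfere. The step needs O–H insertion to beat cyclopropanation, carbonyl ylide formation and carbene dimerisation, which the acidic unhindered phenol, the electron-poor trans-disubstituted acrylate and the slow addition of 16 should secure. It also needs aldol capture to beat proton transfer, which dry conditions, low temperature and the use of 12 as the limiting component beside an excess of the two cheap partners should favour. Because 12 is a single enantiomer, every mis-selected stereoisomer is a diastereomer of 18 and can be removed by chromatography.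

Step 10
Reactants: 18 ethyl (2S,3R)-2-{2-bromo-4-[(E)-3-ethoxy-3-oxoprop-1-enyl]phenoxy}-3-hydroxy-3-[(2R,3R)-2-[3,4-bis(triisopropylsilyloxy)phenyl]-3-[(triisopropylsilyloxy)methyl]-2,3-dihydro-1,4-benzodioxin-6-yl]propanoate
Product: 19 (1R,2R)-2-{2-bromo-4-[(E)-3-hydroxyprop-1-enyl]phenoxy}-1-[(2R,3R)-2-[3,4-bis(triisopropylsilyloxy)phenyl]-3-[(triisopropylsilyloxy)methyl]-2,3-dihydro-1,4-benzodioxin-6-yl]propane-1,3-diol
Conditions: iBu2AlH (7 equiv), CH2Cl2, −78 to −20 °C; aq. Rochelle salt
Reagents that add atoms: none
Why: Hydride reduction of both esters in one operation; iBu2AlH takes the α-aryloxy ester to the C9 alcohol and the cinnamate by 1,2-reduction to the allylic alcohol without touching the alkene, the bromide or the silyl ethers. The descriptor at C8 changes from S to R only because the CIP priorities change.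

Step 11
Reactants: 19 (1R,2R)-2-{2-bromo-4-[(E)-3-hydroxyprop-1-enyl]phenoxy}-1-[(2R,3R)-2-[3,4-bis(triisopropylsilyloxy)phenyl]-3-[(triisopropylsilyloxy)methyl]-2,3-dihydro-1,4-benzodioxin-6-yl]propane-1,3-diol
Product: 20 (1R,2R)-2-{2-bromo-4-[(E)-3-(triisopropylsilyloxy)prop-1-enyl]phenoxy}-1-[(2R,3R)-2-[3,4-bis(triisopropylsilyloxy)phenyl]-3-[(triisopropylsilyloxy)methyl]-2,3-dihydro-1,4-benzodioxin-6-yl]-3-(triisopropylsilyloxy)propan-1-ol
Conditions: TIPSCl (2.4 equiv), imidazole (5 equiv), DMF, 0 °C to rt
Reagents that add atoms: chlorotriisopropylsilane (TIPSCl), CC(C)[Si](Cl)(C(C)C)C(C)C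
Why: Selective silylation of the two primary hydroxyls over the hindered secondary benzylic C7 hydroxyl; C9–OH has to be masked because its alkoxide could close an isomeric benzodioxane in step 12.

Step 12
Reactants: 20 (1R,2R)-2-{2-bromo-4-[(E)-3-(triisopropylsilyloxy)prop-1-enyl]phenoxy}-1-[(2R,3R)-2-[3,4-bis(triisopropylsilyloxy)phenyl]-3-[(triisopropylsilyloxy)methyl]-2,3-dihydro-1,4-benzodioxin-6-yl]-3-(triisopropylsilyloxy)propan-1-ol
Product: 21 (2R,3R)-3-[(2R,3R)-2-[3,4-bis(triisopropylsilyloxy)phenyl]-3-[(triisopropylsilyloxy)methyl]-2,3-dihydro-1,4-benzodioxin-6-yl]-2-[(triisopropylsilyloxy)methyl]-6-[(E)-3-(triisopropylsilyloxy)prop-1-enyl]-2,3-dihydro-1,4-benzodioxine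
Conditions: CuI (10 mol %), 3,4,7,8-tetramethyl-1,10-phenanthroline (20 mol %), Cs2CO3 (2 equiv), toluene, 100 °C
Reagents that add atoms: none
Why: Intramolecular Ullmann-type O-arylation with CuI (monovalent copper); the C7 alkoxide is joined to the ortho bromide in a six-membered ring, only the aryl–O bond is made, so C7 keeps its configuration and the syn (7R,8R) pair becomes the trans dioxane. Copper is preferred to palladium because a secondary benzylic alkoxide on palladium is prone to β-hydride elimination.

Step 13
Reactants: 21 (2R,3R)-3-[(2R,3R)-2-[3,4-bis(triisopropylsilyloxy)phenyl]-3-[(triisopropylsilyloxy)methyl]-2,3-dihydro-1,4-benzodioxin-6-yl]-2-[(triisopropylsilyloxy)methyl]-6-[(E)-3-(triisopropylsilyloxy)prop-1-enyl]-2,3-dihydro-1,4-benzodioxine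
Product: 22 (E)-3-[(2R,3R)-3-[(2R,3R)-2-(3,4-dihydroxyphenyl)-3-(hydroxymethyl)-2,3-dihydro-1,4-benzodioxin-6-yl]-2-(hydroxymethyl)-2,3-dihydro-1,4-benzodioxin-6-yl]prop-2-en-1-ol
Conditions: Bu4NF (7.5 equiv), AcOH (7.5 equiv), THF, 0 °C to rt, argon
Reagents that add atoms: none
Why: Fluoride-induced cleavage of all five silyl ethers; the acetic acid buffer keeps the liberated catechol protonated and spares the cinnamyl alcohol and the benzylic ethers, and no stereocentre is involved.

## Compound list

1 | 3,4-dihydroxybenzaldehyde | O=Cc1ccc(O)c(O)c1 | starting material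
2 | 3,4-bis(triisopropylsilyloxy)benzaldehyde | O=Cc1ccc(O[Si](C(C)C)(C(C)C)C(C)C)c(O[Si](C(C)C)(C(C)C)C(C)C)c1 | intermediate
3 | 4-fluoro-3-hydroxybenzonitrile | N#Cc1ccc(F)c(O)c1 | starting material
4 | (S)-4-benzyl-3-(chloroacetyl)oxazolidin-2-one | O=C(CCl)N1[C@@H](Cc2ccccc2)COC1=O | starting material
5 | (S)-4-benzyl-3-[(5-cyano-2-fluorophenoxy)acetyl]oxazolidin-2-one | N#Cc1ccc(F)c(OCC(=O)N2[C@@H](Cc3ccccc3)COC2=O)c1 | intermediate
6 | dibutylboron (Z)-enolate of 5 | CCCCB(CCCC)O/C(=C\Oc1cc(C#N)ccc1F)N1[C@@H](Cc2ccccc2)COC1=O | intermediate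
7 | (S)-4-benzyl-3-[(2S,3R)-2-(5-cyano-2-fluorophenoxy)-3-hydroxy-3-[3,4-bis(triisopropylsilyloxy)phenyl]propanoyl]oxazolidin-2-one | N#Cc1ccc(F)c(O[C@H](C(=O)N2[C@@H](Cc3ccccc3)COC2=O)[C@H](O)c2ccc(O[Si](C(C)C)(C(C)C)C(C)C)c(O[Si](C(C)C)(C(C)C)C(C)C)c2)c1 | intermediate
8 | 3-{[(1R,2R)-1-[3,4-bis(triisopropylsilyloxy)phenyl]-1,3-dihydroxypropan-2-yl]oxy}-4-fluorobenzonitrile | N#Cc1ccc(F)c(O[C@H](CO)[C@H](O)c2ccc(O[Si](C(C)C)(C(C)C)C(C)C)c(O[Si](C(C)C)(C(C)C)C(C)C)c2)c1 | intermediate
9 | 3-{[(1R,2R)-1-[3,4-bis(triisopropylsilyloxy)phenyl]-1-hydroxy-3-(triisopropylsilyloxy)propan-2-yl]oxy}-4-fluorobenzonitrile | N#Cc1ccc(F)c(O[C@H](CO[Si](C(C)C)(C(C)C)C(C)C)[C@H](O)c2ccc(O[Si](C(C)C)(C(C)C)C(C)C)c(O[Si](C(C)C)(C(C)C)C(C)C)c2)c1 | intermediate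
10 | (2R,3R)-2-[3,4-bis(triisopropylsilyloxy)phenyl]-3-[(triisopropylsilyloxy)methyl]-2,3-dihydro-1,4-benzodioxine-6-carbonitrile | N#Cc1ccc2c(c1)O[C@H](CO[Si](C(C)C)(C(C)C)C(C)C)[C@@H](c1ccc(O[Si](C(C)C)(C(C)C)C(C)C)c(O[Si](C(C)C)(C(C)C)C(C)C)c1)O2 | intermediate
11 | N-(diisobutylaluminio)aldimine derived from 10 | CC(C)C[Al](CC(C)C)N=Cc1ccc2c(c1)O[C@H](CO[Si](C(C)C)(C(C)C)C(C)C)[C@@H](c1ccc(O[Si](C(C)C)(C(C)C)C(C)C)c(O[Si](C(C)C)(C(C)C)C(C)C)c1)O2 | intermediate
12 | (2R,3R)-2-[3,4-bis(triisopropylsilyloxy)phenyl]-3-[(triisopropylsilyloxy)methyl]-2,3-dihydro-1,4-benzodioxine-6-carbaldehyde | O=Cc1ccc2c(c1)O[C@H](CO[Si](C(C)C)(C(C)C)C(C)C)[C@@H](c1ccc(O[Si](C(C)C)(C(C)C)C(C)C)c(O[Si](C(C)C)(C(C)C)C(C)C)c1)O2 | intermediate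
13 | 3-bromo-4-hydroxybenzaldehyde | O=Cc1ccc(O)c(Br)c1 | starting material
14 | ethyl (triphenylphosphoranylidene)acetate | CCOC(=O)C=P(c1ccccc1)(c1ccccc1)c1ccccc1 | starting material
15 | ethyl (E)-3-(3-bromo-4-hydroxyphenyl)prop-2-enoate | CCOC(=O)/C=C/c1ccc(O)c(Br)c1 | intermediate
16 | ethyl diazoacetate | CCOC(=O)C=[N+]=[N-] | starting material
17 | ethyl (E)-3-(3-bromo-4-{[(E)-2-ethoxy-2-hydroxyethenyl]oxy}phenyl)prop-2-enoate (enol) | CCO/C(O)=C/Oc1ccc(/C=C/C(=O)OCC)cc1Br | intermediate
18 | ethyl (2S,3R)-2-{2-bromo-4-[(E)-3-ethoxy-3-oxoprop-1-enyl]phenoxy}-3-hydroxy-3-[(2R,3R)-2-[3,4-bis(triisopropylsilyloxy)phenyl]-3-[(triisopropylsilyloxy)methyl]-2,3-dihydro-1,4-benzodioxin-6-yl]propanoate | CCOC(=O)/C=C/c1ccc(O[C@H](C(=O)OCC)[C@H](O)c2ccc3c(c2)O[C@H](CO[Si](C(C)C)(C(C)C)C(C)C)[C@@H](c2ccc(O[Si](C(C)C)(C(C)C)C(C)C)c(O[Si](C(C)C)(C(C)C)C(C)C)c2)O3)c(Br)c1 | intermediate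
19 | (1R,2R)-2-{2-bromo-4-[(E)-3-hydroxyprop-1-enyl]phenoxy}-1-[(2R,3R)-2-[3,4-bis(triisopropylsilyloxy)phenyl]-3-[(triisopropylsilyloxy)methyl]-2,3-dihydro-1,4-benzodioxin-6-yl]propane-1,3-diol | OC/C=C/c1ccc(O[C@H](CO)[C@H](O)c2ccc3c(c2)O[C@H](CO[Si](C(C)C)(C(C)C)C(C)C)[C@@H](c2ccc(O[Si](C(C)C)(C(C)C)C(C)C)c(O[Si](C(C)C)(C(C)C)C(C)C)c2)O3)c(Br)c1 | intermediate
20 | (1R,2R)-2-{2-bromo-4-[(E)-3-(triisopropylsilyloxy)prop-1-enyl]phenoxy}-1-[(2R,3R)-2-[3,4-bis(triisopropylsilyloxy)phenyl]-3-[(triisopropylsilyloxy)methyl]-2,3-dihydro-1,4-benzodioxin-6-yl]-3-(triisopropylsilyloxy)propan-1-ol | CC(C)[Si](C(C)C)(C(C)C)OC/C=C/c1ccc(O[C@H](CO[Si](C(C)C)(C(C)C)C(C)C)[C@H](O)c2ccc3c(c2)O[C@H](CO[Si](C(C)C)(C(C)C)C(C)C)[C@@H](c2ccc(O[Si](C(C)C)(C(C)C)C(C)C)c(O[Si](C(C)C)(C(C)C)C(C)C)c2)O3)c(Br)c1 | intermediate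
21 | (2R,3R)-3-[(2R,3R)-2-[3,4-bis(triisopropylsilyloxy)phenyl]-3-[(triisopropylsilyloxy)methyl]-2,3-dihydro-1,4-benzodioxin-6-yl]-2-[(triisopropylsilyloxy)methyl]-6-[(E)-3-(triisopropylsilyloxy)prop-1-enyl]-2,3-dihydro-1,4-benzodioxine | CC(C)[Si](C(C)C)(C(C)C)OC/C=C/c1ccc2c(c1)O[C@H](c1ccc3c(c1)O[C@H](CO[Si](C(C)C)(C(C)C)C(C)C)[C@@H](c1ccc(O[Si](C(C)C)(C(C)C)C(C)C)c(O[Si](C(C)C)(C(C)C)C(C)C)c1)O3)[C@@H](CO[Si](C(C)C)(C(C)C)C(C)C)O2 | intermediate
22 | (E)-3-[(2R,3R)-3-[(2R,3R)-2-(3,4-dihydroxyphenyl)-3-(hydroxymethyl)-2,3-dihydro-1,4-benzodioxin-6-yl]-2-(hydroxymethyl)-2,3-dihydro-1,4-benzodioxin-6-yl]prop-2-en-1-ol | OC/C=C/c1ccc2c(c1)O[C@H](c1ccc3c(c1)O[C@H](CO)[C@@H](c1ccc(O)c(O)c1)O3)[C@@H](CO)O2 | target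

## Step count and risks

Total: 13 steps. Longest linear sequence: 11 steps (steps 2, 3, 4, 5, 6, 7, 9, 10, 11, 12, 13); steps 1 and 8 are one-step side branches.

**Step 9 (key step, new method).** The most likely failure is that aldol capture of the enol loses the race against proton transfer. The carbene then ends as the simple O–H insertion product, and the electron-rich aldehyde, a weak electrophile, stays unconsumed. Lesser leaks are poor syn or facial selectivity and a second carbene insertion into the new secondary hydroxyl.

Fallback by known chemistry, setting out from 15 and 12 and returning at 19: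
- Phenol 15 is alkylated with 4 (K2CO3, NaI, MeCN) to (S)-4-benzyl-3-({2-bromo-4-[(E)-3-ethoxy-3-oxoprop-1-enyl]phenoxy}acetyl)oxazolidin-2-one F1.
- Its dibutylboron enolate (Bu2BOTf, iPr2NEt, CH2Cl2, −78 °C) is added to 12 in an Evans syn aldol reaction. This gives the (2S,3R) imide adduct, (S)-4-benzyl-3-[(2S,3R)-2-{2-bromo-4-[(E)-3-ethoxy-3-oxoprop-1-enyl]phenoxy}-3-hydroxy-3-(benzodioxin-6-yl)propanoyl]oxazolidin-2-one F2.
- LiBH4 (THF, MeOH, 0 °C) removes the auxiliary faster than it attacks the cinnamate. This gives ethyl (E)-3-(3-bromo-4-{[(1R,2R)-1,3-dihydroxy-1-(benzodioxin-6-yl)propan-2-yl]oxy}phenyl)prop-2-enoate F3.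
- iBu2AlH (CH2Cl2, −78 °C) reduces the remaining ester to give 19.

This costs three extra steps and a second equivalent of auxiliary.

**Step 12.** Copper insertion into an electron-rich, ortho-alkoxy aryl bromide may be slow at a hindered secondary alkoxide. That leaves time for three side processes: base-induced migration of the C9 silyl group followed by closure through the wrong oxygen, fragmentation of the β-aryloxy alkoxide, and protodebromination.

Fallback reversing the polarity of the arene, setting out from 20 and returning at 21: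
- Miyaura borylation (PdCl2(dppf), divalent palladium; bis(pinacolato)diboron, KOAc, dioxane, 80 °C) gives the pinacol boronate of 20 in place of the bromide, F4.
- An intramolecular Chan–Lam etherification (Cu(OAc)2, divalent copper; pyridine, 4 Å molecular sieves, air, CH2Cl2, rt) closes the same aryl–O bond at room temperature under weakly basic conditions to give 21.

**Step 2.** Acyl transfer from the imide to the phenoxide, with loss of the auxiliary, may compete with O-alkylation.

Fallback that acylates the auxiliary instead of alkylating the phenol, setting out from 3 and returning at 5: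
- 3 is alkylated with tert-butyl bromoacetate (K2CO3, acetone) to tert-butyl (5-cyano-2-fluorophenoxy)acetate F5.
- Trifluoroacetic acid in CH2Cl2 gives (5-cyano-2-fluorophenoxy)acetic acid F6.
- F6 is coupled with (S)-4-benzyloxazolidin-2-one (N,N'-dicyclohexylcarbodiimide, catalytic 4-(dimethylamino)pyridine, CH2Cl2) to give 5.

**Step 13.** The five hindered silyl ethers may cleave incompletely. The free pentahydroxy catechol may also be lost to air oxidation and to adsorption during isolation.

Fallback that changes the isolation, setting out from 21 and returning at 22: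
- After fluoride treatment the crude product is acetylated in the same flask (Ac2O, pyridine) to the stable pentaacetate of 22, F7.
- F7 is purified and then deacetylated with K2CO3 in degassed MeOH at 0 °C under argon to give 22.

## Further compounds

F1 | step 9 | (S)-4-benzyl-3-({2-bromo-4-[(E)-3-ethoxy-3-oxoprop-1-enyl]phenoxy}acetyl)oxazolidin-2-one | CCOC(=O)/C=C/c1ccc(OCC(=O)N2[C@@H](Cc3ccccc3)COC2=O)c(Br)c1
F2 | step 9 | (S)-4-benzyl-3-[(2S,3R)-2-{2-bromo-4-[(E)-3-ethoxy-3-oxoprop-1-enyl]phenoxy}-3-hydroxy-3-[(2R,3R)-2-[3,4-bis(triisopropylsilyloxy)phenyl]-3-[(triisopropylsilyloxy)methyl]-2,3-dihydro-1,4-benzodioxin-6-yl]propanoyl]oxazolidin-2-one | CCOC(=O)/C=C/c1ccc(O[C@H](C(=O)N2[C@@H](Cc3ccccc3)COC2=O)[C@H](O)c2ccc3c(c2)O[C@H](CO[Si](C(C)C)(C(C)C)C(C)C)[C@@H](c2ccc(O[Si](C(C)C)(C(C)C)C(C)C)c(O[Si](C(C)C)(C(C)C)C(C)C)c2)O3)c(Br)c1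
F3 | step 9 | ethyl (E)-3-(3-bromo-4-{[(1R,2R)-1,3-dihydroxy-1-[(2R,3R)-2-[3,4-bis(triisopropylsilyloxy)phenyl]-3-[(triisopropylsilyloxy)methyl]-2,3-dihydro-1,4-benzodioxin-6-yl]propan-2-yl]oxy}phenyl)prop-2-enoate | CCOC(=O)/C=C/c1ccc(O[C@H](CO)[C@H](O)c2ccc3c(c2)O[C@H](CO[Si](C(C)C)(C(C)C)C(C)C)[C@@H](c2ccc(O[Si](C(C)C)(C(C)C)C(C)C)c(O[Si](C(C)C)(C(C)C)C(C)C)c2)O3)c(Br)c1
F4 | step 12 | pinacol boronate of 20 (4,4,5,5-tetramethyl-1,3,2-dioxaborolan-2-yl in place of bromine) | CC(C)[Si](C(C)C)(C(C)C)OC/C=C/c1ccc(O[C@H](CO[Si](C(C)C)(C(C)C)C(C)C)[C@H](O)c2ccc3c(c2)O[C@H](CO[Si](C(C)C)(C(C)C)C(C)C)[C@@H](c2ccc(O[Si](C(C)C)(C(C)C)C(C)C)c(O[Si](C(C)C)(C(C)C)C(C)C)c2)O3)c(B2OC(C)(C)C(C)(C)O2)c1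
F5 | step 2 | tert-butyl (5-cyano-2-fluorophenoxy)acetate | CC(C)(C)OC(=O)COc1cc(C#N)ccc1F
F6 | step 2 | (5-cyano-2-fluorophenoxy)acetic acid | OC(=O)COc1cc(C#N)ccc1F
F7 | step 13 | pentaacetate of 22 | CC(=O)OC/C=C/c1ccc2c(c1)O[C@H](c1ccc3c(c1)O[C@H](COC(C)=O)[C@@H](c1ccc(OC(C)=O)c(OC(C)=O)c1)O3)[C@@H](COC(C)=O)O2
A1 | alternative 1 | (R)-3-(3,4-dihydroxyphenyl)lactic acid (danshensu) | OC(=O)[C@H](O)Cc1ccc(O)c(O)c1
A2 | alternative 1 | methyl 3-{[(2S)-1-(3,4-dihydroxyphenyl)-3-hydroxypropan-2-yl]oxy}-4-hydroxybenzoate | COC(=O)c1ccc(O)c(O[C@H](CO)Cc2ccc(O)c(O)c2)c1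
A3 | alternative 1 | methyl (2R,3R)-2-(3,4-dihydroxyphenyl)-3-(hydroxymethyl)-2,3-dihydro-1,4-benzodioxine-6-carboxylate | COC(=O)c1ccc2c(c1)O[C@H](CO)[C@@H](c1ccc(O)c(O)c1)O2
A4 | alternative 2 | methyl (2E,4S)-4-[3,4-bis(benzyloxy)phenyl]-4-(4-cyano-2-hydroxyphenoxy)but-2-enyl carbonate | N#Cc1ccc(O[C@@H](/C=C/COC(=O)OC)c2ccc(OCc3ccccc3)c(OCc3ccccc3)c2)c(O)c1
A5 | alternative 2 | (2R,3R)-2-[3,4-bis(benzyloxy)phenyl]-3-vinyl-2,3-dihydro-1,4-benzodioxine-6-carbonitrile | N#Cc1ccc2c(c1)O[C@H](C=C)[C@@H](c1ccc(OCc3ccccc3)c(OCc3ccccc3)c1)O2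
A6 | alternative 3 | (1R,2R)-diyne: C7 ethynyl ether and C8 (trimethylsilyl)ethynyl ether of the C9-silylated triol on the tert-butyldimethylsilyl-protected ring B and C benzodioxane | C#CO[C@H](c1ccc2c(c1)O[C@H](CO[Si](C)(C)C(C)(C)C)[C@@H](c1ccc(O[Si](C)(C)C(C)(C)C)c(O[Si](C)(C)C(C)(C)C)c1)O2)[C@@H](CO[Si](C)(C)C(C)(C)C)OC#C[Si](C)(C)C
A7 | alternative 3 | (E)-tert-butyldimethyl(pent-2-en-4-ynyloxy)silane | C#C/C=C/CO[Si](C)(C)C(C)(C)C
A8 | alternative 3 | fully tert-butyldimethylsilylated target with a trimethylsilyl group on ring A | CC(C)(C)[Si](C)(C)OC/C=C/c1cc([Si](C)(C)C)c2c(c1)O[C@H](c1ccc3c(c1)O[C@H](CO[Si](C)(C)C(C)(C)C)[C@@H](c1ccc(O[Si](C)(C)C(C)(C)C)c(O[Si](C)(C)C(C)(C)C)c1)O3)[C@@H](CO[Si](C)(C)C(C)(C)C)O2
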